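**Retrosynthetic overview**
1. Target 24 ⇐ tri-O-benzyl flavone 23 (hydrogenolysis) ⇐ 1,3-diketone 22; acid cyclodehydration closes the pyranone (ring C), the last ring formed.
2. 22 ⇐ crossed Claisen condensation of the ring A methyl ketone 20, already carrying the (R)-N-methylpyrrolidine, with the ring B ester 21; this is the fragment-joining C–C bond.
3. 20 ⇐ N-sulfinylpyrrolidine aryl bromide 16 (Br to acetyl via the aryllithium, N–S and MOM cleavage, N-methylation).
4. 16 ⇐ (S)-sulfinyl aldimine 11: diastereoselective allylation sets C-2, then hydroboration and N-alkylation close the pyrrolidine, the first ring formed.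
5. 11 ⇐ hexasubstituted aldehyde 9 ⇐ symmetric phenol 6 (ortho-formylation, bromination, MOM) ⇐ methyl 4-O-methylgallate 1 (benzylation, ester to aldehyde, Baeyer–Villiger).

Assumption: the facial sense of the sulfinimine allylation follows the usual cyclic chelate model for aryl aldimines ((S)-sulfinyl gives (R)-carbon) and is confirmed at sulfinamide 12; compounds 1, 10 and 21 are bought.

**Route**

Step 1
Reactants: 1 methyl 3,5-dihydroxy-4-methoxybenzoate
Product: 2 methyl 3,5-bis(benzyloxy)-4-methoxybenzoate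
Conditions: BnBr (2.4 equiv), K2CO3, DMF, 60 °C
Reagents that add atoms: benzyl bromide, BrCc1ccccc1
Why: Williamson ether synthesis on the two equivalent phenols under carbonate conditions that leave the methyl ester and the methyl ether untouched.

Step 2
Reactants: 2 methyl 3,5-bis(benzyloxy)-4-methoxybenzoate
Product: 3 [3,5-bis(benzyloxy)-4-methoxyphenyl]methanol
Conditions: LiAlH4, THF, 0 °C to rt
Reagents that add atoms: none
Why: Hydride reduction of the ester to the primary benzylic alcohol, to which aryl benzyl and methyl ethers are inert.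

Step 3
Reactants: 3 [3,5-bis(benzyloxy)-4-methoxyphenyl]methanol
Product: 4 3,5-bis(benzyloxy)-4-methoxybenzaldehyde
Conditions: activated MnO2 (10 equiv), CH2Cl2, rt
Reagents that add atoms: none
Why: Chemoselective benzylic alcohol oxidation with MnO2 stops cleanly at the aldehyde.

Step 4
Reactants: 4 3,5-bis(benzyloxy)-4-methoxybenzaldehyde
Product: 6 3,5-bis(benzyloxy)-4-methoxyphenol, via aryl formate 5 (not isolated)
Conditions: mCPBA, CH2Cl2, 0 °C to rt; then K2CO3, MeOH, rt
Reagents that add atoms: mCPBA, O=C(OO)c1cccc(Cl)c1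
Why: Baeyer–Villiger (Dakin-type) oxidation in which the electron-rich trialkoxyaryl group migrates in preference to hydrogen, followed by mild methanolysis of the formate to the phenol.

Step 5
Reactants: 6 3,5-bis(benzyloxy)-4-methoxyphenol
Product: 7 2,4-bis(benzyloxy)-6-hydroxy-3-methoxybenzaldehyde
Conditions: MgCl2, Et3N, (CH2O)n, MeCN, reflux
Reagents that add atoms: paraformaldehyde (formaldehyde unit), C=O
Why: Casnati–Skattebøl ortho-formylation, in which the magnesium phenoxide delivers formaldehyde only to an ortho position, and the two ortho positions of 6 are equivalent so a single aldehyde results.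

Step 6
Reactants: 7 2,4-bis(benzyloxy)-6-hydroxy-3-methoxybenzaldehyde
Product: 8 2,4-bis(benzyloxy)-5-bromo-6-hydroxy-3-methoxybenzaldehyde
Conditions: NBS (1.05 equiv), MeCN, 0 °C
Reagents that add atoms: N-bromosuccinimide, O=C1CCC(=O)N1Br
Why: Electrophilic aromatic bromination at the only remaining ring CH, which is activated by the ortho hydroxyl and the ortho and para benzyloxy groups, installs the handle for the later acetyl group.

Step 7
Reactants: 8 2,4-bis(benzyloxy)-5-bromo-6-hydroxy-3-methoxybenzaldehyde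
Product: 9 2,4-bis(benzyloxy)-5-bromo-3-methoxy-6-(methoxymethoxy)benzaldehyde
Conditions: NaH, MOMCl, DMF, 0 °C to rt
Reagents that add atoms: chloromethyl methyl ether, COCCl
Why: O-alkylation of the phenoxide (acetal protection) masks the one phenol that will later form the pyranone oxygen with a group that is orthogonal to the two benzyl ethers.

Step 8
Reactants: 9 2,4-bis(benzyloxy)-5-bromo-3-methoxy-6-(methoxymethoxy)benzaldehyde; 10 (S)-2-methylpropane-2-sulfinamide
Product: 11 (S)-N-[(E)-[2,4-bis(benzyloxy)-5-bromo-3-methoxy-6-(methoxymethoxy)phenyl]methylidene]-2-methylpropane-2-sulfinamide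
Conditions: Ti(OEt)4 (2 equiv), THF, 60 °C
Reagents that add atoms: none
Why: Ellman sulfinimine condensation, with Ti(OEt)4 acting as Lewis acid and water scavenger, gives the E-aldimine even from a di-ortho-substituted aldehyde.

Step 9
Reactants: 11 (S)-N-[(E)-[2,4-bis(benzyloxy)-5-bromo-3-methoxy-6-(methoxymethoxy)phenyl]methylidene]-2-methylpropane-2-sulfinamide
Product: 12 (S)-N-[(1R)-1-[2,4-bis(benzyloxy)-5-bromo-3-methoxy-6-(methoxymethoxy)phenyl]but-3-en-1-yl]-2-methylpropane-2-sulfinamide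
Conditions: allyl bromide (3 equiv), In powder (indium metal, 2 equiv), THF, 60 °C
Reagents that add atoms: allyl bromide, C=CCBr
Why: Barbier-type allylation of the N-sulfinyl aldimine through a chair transition state with the metal held by N and the sulfinyl oxygen delivers allyl to the Re face of the (S)-sulfinyl imine, setting the (R) benzylic stereocentre, and the minor diastereomer is removed by chromatography.

Step 10
Reactants: 12 (S)-N-[(1R)-1-[2,4-bis(benzyloxy)-5-bromo-3-methoxy-6-(methoxymethoxy)phenyl]but-3-en-1-yl]-2-methylpropane-2-sulfinamide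
Product: 14 (S)-N-[(1R)-1-[2,4-bis(benzyloxy)-5-bromo-3-methoxy-6-(methoxymethoxy)phenyl]-4-hydroxybutyl]-2-methylpropane-2-sulfinamide, via alkyl-9-BBN borane 13 (not isolated)
Conditions: 9-BBN (3 equiv), THF, 0 °C to rt; then NaBO3·4H2O, THF/H2O, rt
Reagents that add atoms: sodium perborate (NaBO3·4H2O), [Na+].[O-]OB=O
Why: Anti-Markovnikov hydroboration–oxidation with the bulky borane gives only the primary alcohol, and perborate oxidises the C–B bond without touching the sulfinamide, the aryl bromide or the stereocentre.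

Step 11
Reactants: 14 (S)-N-[(1R)-1-[2,4-bis(benzyloxy)-5-bromo-3-methoxy-6-(methoxymethoxy)phenyl]-4-hydroxybutyl]-2-methylpropane-2-sulfinamide
Product: 16 (2R)-2-[2,4-bis(benzyloxy)-5-bromo-3-methoxy-6-(methoxymethoxy)phenyl]-1-[(S)-tert-butylsulfinyl]pyrrolidine, via primary mesylate 15 (not isolated)
Conditions: MsCl, Et3N, CH2Cl2, 0 °C; then NaH, THF, 0 °C to rt
Reagents that add atoms: none
Why: Mesylation followed by intramolecular SN2 N-alkylation (5-exo-tet) of the sulfinamide anion closes the pyrrolidine at the remote primary carbon, so the benzylic stereocentre is not involved.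

Step 12
Reactants: 16 (2R)-2-[2,4-bis(benzyloxy)-5-bromo-3-methoxy-6-(methoxymethoxy)phenyl]-1-[(S)-tert-butylsulfinyl]pyrrolidine
Product: 18 1-[2,4-bis(benzyloxy)-5-[(2R)-1-[(S)-tert-butylsulfinyl]pyrrolidin-2-yl]-3-methoxy-6-(methoxymethoxy)phenyl]ethan-1-one, via aryllithium 17 (not isolated)
Conditions: n-BuLi (1.05 equiv), THF, –78 °C, 10 min; then MeC(O)N(OMe)Me, –78 to 0 °C; H2O
Reagents that add atoms: N-methoxy-N-methylacetamide, CC(=O)N(C)OC
Why: Lithium–bromine exchange outruns any deprotonation or attack at the hindered sulfinyl sulfur at –78 °C, and Weinreb ketone synthesis on the alkoxy-chelated aryllithium stops at the ketone because the tetrahedral chelate survives until work-up.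

Step 13
Reactants: 18 1-[2,4-bis(benzyloxy)-5-[(2R)-1-[(S)-tert-butylsulfinyl]pyrrolidin-2-yl]-3-methoxy-6-(methoxymethoxy)phenyl]ethan-1-one
Product: 19 1-[2,4-bis(benzyloxy)-6-hydroxy-3-methoxy-5-[(2R)-pyrrolidin-2-yl]phenyl]ethan-1-one
Conditions: HCl (4 M in dioxane, 5 equiv), MeOH, rt; NaHCO3 work-up
Reagents that add atoms: none
Why: Acid-catalysed methanolysis cleaves both the N–S bond of the sulfinamide and the MOM acetal (activated by the ortho carbonyl) at room temperature, while benzyl ethers, the ketone and the stereocentre are unaffected.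

Step 14
Reactants: 19 1-[2,4-bis(benzyloxy)-6-hydroxy-3-methoxy-5-[(2R)-pyrrolidin-2-yl]phenyl]ethan-1-one
Product: 20 1-[2,4-bis(benzyloxy)-6-hydroxy-3-methoxy-5-[(2R)-1-methylpyrrolidin-2-yl]phenyl]ethan-1-one
Conditions: aq. CH2O (37%), NaBH(OAc)3, ClCH2CH2Cl, rt
Reagents that add atoms: formaldehyde, C=O
Why: Reductive amination, in which the iminium ion is reduced much faster than the hindered hydrogen-bonded aryl ketone, and the fully substituted ring offers no site for competing hydroxymethylation.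

Step 15
Reactants: 20 1-[2,4-bis(benzyloxy)-6-hydroxy-3-methoxy-5-[(2R)-1-methylpyrrolidin-2-yl]phenyl]ethan-1-one; 21 methyl 4-(benzyloxy)benzoate
Product: 22 1-[2,4-bis(benzyloxy)-6-hydroxy-3-methoxy-5-[(2R)-1-methylpyrrolidin-2-yl]phenyl]-3-[4-(benzyloxy)phenyl]propane-1,3-dione
Conditions: NaH (5 equiv), DMF, 0 °C to rt; then H2O, adjust to pH 7–8
Reagents that add atoms: none
Why: Crossed Claisen condensation in which the phenoxide–enolate dianion of 20 attacks the non-enolisable benzoate and the equilibrium is pulled over by deprotonation of the 1,3-diketone, under basic conditions that cannot epimerise the non-acidic benzylic amine centre.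

Step 16
Reactants: 22 1-[2,4-bis(benzyloxy)-6-hydroxy-3-methoxy-5-[(2R)-1-methylpyrrolidin-2-yl]phenyl]-3-[4-(benzyloxy)phenyl]propane-1,3-dione
Product: 23 5,7-bis(benzyloxy)-2-[4-(benzyloxy)phenyl]-6-methoxy-8-[(2R)-1-methylpyrrolidin-2-yl]-4H-chromen-4-one
Conditions: conc. HCl (5 equiv), MeOH/THF, 50 °C; NaHCO3 work-up
Reagents that add atoms: none
Why: Acid-catalysed cyclodehydration of the o-hydroxyaryl 1,3-diketone closes the pyranone through the only free phenol (the former MOM site), which fixes the pyrrolidine at C-8 and the methoxy group at C-6.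

Step 17
Reactants: 23 5,7-bis(benzyloxy)-2-[4-(benzyloxy)phenyl]-6-methoxy-8-[(2R)-1-methylpyrrolidin-2-yl]-4H-chromen-4-one
Product: 24 5,7-dihydroxy-2-(4-hydroxyphenyl)-6-methoxy-8-[(2R)-1-methylpyrrolidin-2-yl]-4H-chromen-4-one
Conditions: H2 (1 atm), 10% Pd/C, THF/MeOH, rt, stopped after uptake of 3 equiv
Reagents that add atoms: none
Why: Catalytic hydrogenolysis removes the three O-benzyl ethers under neutral conditions far faster than it cleaves the hindered ring C–N bond or reduces the chromone alkene, so the stereocentre and the methyl ether are kept.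

**Compound list**
1 | methyl 3,5-dihydroxy-4-methoxybenzoate | COC(=O)c1cc(O)c(OC)c(O)c1 | starting material
2 | methyl 3,5-bis(benzyloxy)-4-methoxybenzoate | COC(=O)c1cc(OCc2ccccc2)c(OC)c(OCc2ccccc2)c1 | intermediate
3 | [3,5-bis(benzyloxy)-4-methoxyphenyl]methanol | OCc1cc(OCc2ccccc2)c(OC)c(OCc2ccccc2)c1 | intermediate
4 | 3,5-bis(benzyloxy)-4-methoxybenzaldehyde | O=Cc1cc(OCc2ccccc2)c(OC)c(OCc2ccccc2)c1 | intermediate
5 | 3,5-bis(benzyloxy)-4-methoxyphenyl formate | O=COc1cc(OCc2ccccc2)c(OC)c(OCc2ccccc2)c1 | intermediate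
6 | 3,5-bis(benzyloxy)-4-methoxyphenol | Oc1cc(OCc2ccccc2)c(OC)c(OCc2ccccc2)c1 | intermediate
7 | 2,4-bis(benzyloxy)-6-hydroxy-3-methoxybenzaldehyde | O=Cc1c(O)cc(OCc2ccccc2)c(OC)c1OCc1ccccc1 | intermediate
8 | 2,4-bis(benzyloxy)-5-bromo-6-hydroxy-3-methoxybenzaldehyde | O=Cc1c(O)c(Br)c(OCc2ccccc2)c(OC)c1OCc1ccccc1 | intermediate
9 | 2,4-bis(benzyloxy)-5-bromo-3-methoxy-6-(methoxymethoxy)benzaldehyde | O=Cc1c(OCOC)c(Br)c(OCc2ccccc2)c(OC)c1OCc1ccccc1 | intermediate
10 | (S)-2-methylpropane-2-sulfinamide | CC(C)(C)[S@](=O)N | starting material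
11 | (S)-N-[(E)-[2,4-bis(benzyloxy)-5-bromo-3-methoxy-6-(methoxymethoxy)phenyl]methylidene]-2-methylpropane-2-sulfinamide | CC(C)(C)[S@](=O)/N=C/c1c(OCOC)c(Br)c(OCc2ccccc2)c(OC)c1OCc1ccccc1 | intermediate
12 | (S)-N-[(1R)-1-[2,4-bis(benzyloxy)-5-bromo-3-methoxy-6-(methoxymethoxy)phenyl]but-3-en-1-yl]-2-methylpropane-2-sulfinamide | C=CC[C@@H](N[S@@](=O)C(C)(C)C)c1c(OCOC)c(Br)c(OCc2ccccc2)c(OC)c1OCc1ccccc1 | intermediate
13 | (S)-N-[(1R)-1-[2,4-bis(benzyloxy)-5-bromo-3-methoxy-6-(methoxymethoxy)phenyl]-4-(9-borabicyclo[3.3.1]nonan-9-yl)butyl]-2-methylpropane-2-sulfinamide | B1(CCC[C@@H](N[S@@](=O)C(C)(C)C)c2c(OCOC)c(Br)c(OCc3ccccc3)c(OC)c2OCc2ccccc2)C2CCCC1CCC2 | intermediate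
14 | (S)-N-[(1R)-1-[2,4-bis(benzyloxy)-5-bromo-3-methoxy-6-(methoxymethoxy)phenyl]-4-hydroxybutyl]-2-methylpropane-2-sulfinamide | OCCC[C@@H](N[S@@](=O)C(C)(C)C)c1c(OCOC)c(Br)c(OCc2ccccc2)c(OC)c1OCc1ccccc1 | intermediate
15 | (4R)-4-[2,4-bis(benzyloxy)-5-bromo-3-methoxy-6-(methoxymethoxy)phenyl]-4-[[(S)-tert-butylsulfinyl]amino]butyl methanesulfonate | CS(=O)(=O)OCCC[C@@H](N[S@@](=O)C(C)(C)C)c1c(OCOC)c(Br)c(OCc2ccccc2)c(OC)c1OCc1ccccc1 | intermediate
16 | (2R)-2-[2,4-bis(benzyloxy)-5-bromo-3-methoxy-6-(methoxymethoxy)phenyl]-1-[(S)-tert-butylsulfinyl]pyrrolidine | COCOc1c(Br)c(OCc2ccccc2)c(OC)c(OCc2ccccc2)c1[C@H]1CCCN1[S@@](=O)C(C)(C)C | intermediate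
17 | [2,4-bis(benzyloxy)-5-[(2R)-1-[(S)-tert-butylsulfinyl]pyrrolidin-2-yl]-3-methoxy-6-(methoxymethoxy)phenyl]lithium | [Li]c1c(OCOC)c([C@H]2CCCN2[S@@](=O)C(C)(C)C)c(OCc2ccccc2)c(OC)c1OCc1ccccc1 | intermediate
18 | 1-[2,4-bis(benzyloxy)-5-[(2R)-1-[(S)-tert-butylsulfinyl]pyrrolidin-2-yl]-3-methoxy-6-(methoxymethoxy)phenyl]ethan-1-one | CC(=O)c1c(OCOC)c([C@H]2CCCN2[S@@](=O)C(C)(C)C)c(OCc2ccccc2)c(OC)c1OCc1ccccc1 | intermediate
19 | 1-[2,4-bis(benzyloxy)-6-hydroxy-3-methoxy-5-[(2R)-pyrrolidin-2-yl]phenyl]ethan-1-one | CC(=O)c1c(O)c([C@H]2CCCN2)c(OCc2ccccc2)c(OC)c1OCc1ccccc1 | intermediate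
20 | 1-[2,4-bis(benzyloxy)-6-hydroxy-3-methoxy-5-[(2R)-1-methylpyrrolidin-2-yl]phenyl]ethan-1-one | CC(=O)c1c(O)c([C@H]2CCCN2C)c(OCc2ccccc2)c(OC)c1OCc1ccccc1 | intermediate
21 | methyl 4-(benzyloxy)benzoate | COC(=O)c1ccc(OCc2ccccc2)cc1 | starting material
22 | 1-[2,4-bis(benzyloxy)-6-hydroxy-3-methoxy-5-[(2R)-1-methylpyrrolidin-2-yl]phenyl]-3-[4-(benzyloxy)phenyl]propane-1,3-dione | O=C(CC(=O)c1ccc(OCc2ccccc2)cc1)c1c(O)c([C@H]2CCCN2C)c(OCc2ccccc2)c(OC)c1OCc1ccccc1 | intermediate
23 | 5,7-bis(benzyloxy)-2-[4-(benzyloxy)phenyl]-6-methoxy-8-[(2R)-1-methylpyrrolidin-2-yl]-4H-chromen-4-one | COc1c(OCc2ccccc2)c([C@H]2CCCN2C)c2oc(-c3ccc(OCc4ccccc4)cc3)cc(=O)c2c1OCc1ccccc1 | intermediate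
24 | 5,7-dihydroxy-2-(4-hydroxyphenyl)-6-methoxy-8-[(2R)-1-methylpyrrolidin-2-yl]-4H-chromen-4-one | COc1c(O)c([C@H]2CCCN2C)c2oc(-c3ccc(O)cc3)cc(=O)c2c1O | target

**Step count**
Total steps: 17. Longest linear sequence: 17 steps (1 to 24); 10 and 21 are bought and enter at steps 8 and 15.

**Three steps most likely to fail, each with a fallback**

Step 9. The aldimine 11 is di-ortho-substituted and carries alkoxy groups that can bind the metal, so the allylation may be slow or less diastereoselective than usual. The fallback sets out from 11. Addition of 3-[(tert-butyldimethylsilyl)oxy]propylmagnesium bromide in CH2Cl2 at –48 °C, a Grignard addition through the six-membered Mg-chelated transition state with the same Re-face delivery, gives the silyl ether (S)-N-[(1R)-1-[2,4-bis(benzyloxy)-5-bromo-3-methoxy-6-(methoxymethoxy)phenyl]-4-[(tert-butyldimethylsilyl)oxy]butyl]-2-methylpropane-2-sulfinamide F1. TBAF in THF then removes the silyl group and the route is rejoined at alcohol 14, so that both the allylation and the hydroboration are bypassed.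

Step 12. The aryllithium 17 is flanked by two alkoxy groups and may deprotonate the Weinreb amide instead of adding to it, returning the debrominated arene. The fallback sets out from 16. The same lithium–bromine exchange is followed by trapping with acetaldehyde, a small and fast electrophile, to give the secondary alcohol 1-[2,4-bis(benzyloxy)-5-[(2R)-1-[(S)-tert-butylsulfinyl]pyrrolidin-2-yl]-3-methoxy-6-(methoxymethoxy)phenyl]ethan-1-ol F2 as a mixture at the carbinol carbon. Oxidation with Dess–Martin periodinane in CH2Cl2 removes that centre and comes back to the route at ketone 18.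

Step 15. The 4-benzyloxybenzoate is a deactivated electrophile and the enolate sits next to a hindered, fully substituted ring, so the intermolecular condensation may stall. The fallback sets out from 20. O-Acylation of the phenol with 4-(benzyloxy)benzoyl chloride (pyridine, DMAP, CH2Cl2) gives the aryl ester 2-acetyl-3,5-bis(benzyloxy)-4-methoxy-6-[(2R)-1-methylpyrrolidin-2-yl]phenyl 4-(benzyloxy)benzoate F3. Baker–Venkataraman rearrangement (KOtBu, THF, rt) then transfers the aroyl group intramolecularly to the ketone enolate carbon and comes back to the route at diketone 22.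

**Further compounds**
F1 | step 9 | (S)-N-[(1R)-1-[2,4-bis(benzyloxy)-5-bromo-3-methoxy-6-(methoxymethoxy)phenyl]-4-[(tert-butyldimethylsilyl)oxy]butyl]-2-methylpropane-2-sulfinamide | CC(C)(C)[Si](C)(C)OCCC[C@@H](N[S@@](=O)C(C)(C)C)c1c(OCOC)c(Br)c(OCc2ccccc2)c(OC)c1OCc1ccccc1
F2 | step 12 | 1-[2,4-bis(benzyloxy)-5-[(2R)-1-[(S)-tert-butylsulfinyl]pyrrolidin-2-yl]-3-methoxy-6-(methoxymethoxy)phenyl]ethan-1-ol | CC(O)c1c(OCOC)c([C@H]2CCCN2[S@@](=O)C(C)(C)C)c(OCc2ccccc2)c(OC)c1OCc1ccccc1
F3 | step 15 | 2-acetyl-3,5-bis(benzyloxy)-4-methoxy-6-[(2R)-1-methylpyrrolidin-2-yl]phenyl 4-(benzyloxy)benzoate | CC(=O)c1c(OC(=O)c2ccc(OCc3ccccc3)cc2)c([C@H]2CCCN2C)c(OCc2ccccc2)c(OC)c1OCc1ccccc1
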